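The earlier runs and the new flask stem from a simulated flask from invented constants; noise was put on by code.

One pass of the catalyst cannot make the whole charge: at 8.5 mol%, each catalyst molecule has to go round 11.8 times, so you should count turnovers.

| flask | substrate | reagent | free catalyst | remark | time |
|---|---|---|---|---|---|
| delta | 0.025 M (fed, over 3.0 d) | 1 equiv | 8.5 mol% | run made earlier |  |
| theta | 0.038 M (fed, over 3.0 d) | 1 equiv | 8.5 mol% | run made earlier |  |
| eta | 0.050 M (fed, over 3.0 d) | 2 equiv | 8.5 mol% | run made earlier |  |
| red | 0.050 M (fed, over 3.0 d) | 1.00 equiv | 8.5 mol% |  | 3.0 d |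
| grey | 0.050 M | 1.00 equiv | 8.5 mol% | everything together at the start | 3.0 d |

| run | time / d | product / % |
|---|---|---|
| delta | 0.333 | 0.8 |
| delta | 0.833 | 1.5 |
| delta | 1.67 | 7.2 |
| delta | 2.50 | 12.6 |
| delta | 4.00 | 30.4 |
| theta | 0.333 | 0 |
| theta | 0.833 | 2.0 |
| theta | 1.67 | 9.0 |
| theta | 2.50 | 17.1 |
| theta | 4.00 | 31.5 |
| eta | 0.250 | 0.3 |
| eta | 0.500 | 0.4 |
| eta | 1.04 | 3.4 |
| eta | 2.08 | 15.0 |
| eta | 4.00 | 37.9 |

(each reading ± 1 percentage point)

- the numbers in the tables scatter by 1 percentage point (one standard deviation)
- percentages count the whole charge, also what has not yet gone in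

- the flask that ends with the higher amount of product, in percent of the substrate charged, or "neither" when 2 percentage points or less lies between them (red / grey / neither)
- final product, as a percentage of the substrate charged, in red
- final product, as a percentage of the substrate charged, in grey

Eta has the same substrate charge as red and grey. Between 2.08 d and 4.00 d its product climbs by a fraction 0.119 d⁻¹ of the charge, which is 1.40 d⁻¹ in turnovers. Multiply that by the loading and the time and you have the capacity number 35.8%: the fraction of the charge the catalyst passes on if it holds that pace throughout.

My reckoning reads grey, with its substrate present from the start, directly as 35.8%. Red must wait for its feed. Eta's line, extended back, reaches zero at 0.822 d, so red gets 26.0%, less than grey.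

One number was not quite enough, then: red needed the lag as well. The same count over the last two readings gives 35.6% from delta and 28.8% from theta. Delta's figure stands beside eta's 35.8% and theta's lies below it, though eta had 2 equiv of reagent; each figure rests on two readings that scatter by 1 percentage point.

The forecast, reckoning first order in substrate, gives 22.5% (19% to 26%) for red and 38% (31% to 44%) for grey: “Grey should therefore win clearly”.

The simulation gives 24.2% in red and 34.9% in grey, so grey ends higher, as forecast.

    reagent + catalyst intermediate A ⇌ catalyst intermediate B (K = 1100 L mol⁻¹, k = 1.80 L mol⁻¹ min⁻¹)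
    catalyst intermediate B → by-product + catalyst intermediate C (k = 0.00128 min⁻¹)
    catalyst intermediate C ⇌ free catalyst + product (K = 0.848 M, k = 0.0689 min⁻¹)
    substrate + free catalyst → catalyst intermediate A (k = 0.144 L mol⁻¹ min⁻¹)

Grey's result stands beside 35.8%, and the way the substrate goes in opens the 11 points gap to red. In grey at 3.00 d, catalyst intermediate B, the resting state, holds 72.6% of the catalyst. Its breakdown constant on that share gives 1.34 d⁻¹, beside the 1.40 d⁻¹ read from eta. Carried to a neighbour of grey charged with 14 mol% of free catalyst, the capacity number becomes 58.9%, and that flask gave 54.4%.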